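Read at 30.0 s, the green flask holds 29.0% target and the red run 21.8%, a ratio of 1.33, though green was charged 1.94 times as much second substrate.

in all of them: starting material 0.050 M

| charge | second substrate | free enzyme | remark |
|---|---|---|---|
| green | 0.035 M | 5 µM | the very flask that is asked about, followed so far |
| red | 0.018 M | 5 µM | run made earlier |
| flask | 0.0350 M | 5.0 µM |  |

| run | time / s | target / % | starting material / % |
|---|---|---|---|
| green | 10.0 | 10.9 | 88.5 |
| green | 15.0 | 14.5 | 84.6 |
| green | 20.0 | 20.2 | 79.2 |
| green | 30.0 | 29.0 | 70.9 |
| green | 40.0 | 37.8 | 64.8 |
| red | 10.0 | 7.0 | 90.9 |
| red | 30.0 | 21.8 | 78.8 |
| red | 60.0 | 33.2 | 66.4 |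
| red | 80.0 | 33.8 | 66.2 |
| red | 120 | 35.5 | 64.4 |

(standard deviation of a reading: 1 percentage point)

- apparent order in second substrate when 5.0% of the starting material are converted (percent change of the rate of making target for one percent more second substrate charged)
- apparent order in free enzyme when 5.0% of the starting material are converted (percent change of the rate of making target for one percent more free enzyme charged)

- no earlier run changes the charge of free enzyme; that part of a forecast is a guess

Take two extremes you can solve in your head. If the rate followed second substrate in proportion, that ratio would be 1.94; if the catalyst were always full of it, the ratio would be 1. The reading lies between, so I put the flask on a saturation curve, where the rate is half its full value at a fraction h of green's charge.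

Work with the fraction left, not the charge. The red run reads 35.5% at 120 s, close to the 36.0% its charge allows, so second substrate is its limiting reagent and each target takes one. Averaged over the first 30.0 s, second substrate stands at 0.793 of green's charge in green and 0.359 of that charge in red, so the curve gives h = 0.297. At 5.0% conversion green has 0.929 of its second substrate left, so the open share, h over h plus the fraction left, is 0.243. One percent more charged is 1.08 percent more present, so my order is 0.261, rough given a scatter of 1 percentage point. No run changes the free enzyme, so I guess first order there.

The forecast gave 0.42 (0.15 to 0.7) in second substrate, higher than mine, starting from “the order is about 0.45 between the two charges”, and guessed 1 (0.75 to 1.2) in free enzyme.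

The flask gives order 0.20 in second substrate and 0.93 in free enzyme, so the open share of 0.243 and my order of 0.261 both stand above the simulated order in second substrate.

    starting material + free enzyme ⇌ first complex (K = 330 /M, k = 10100 /M/s)
    first complex ⇌ loaded enzyme + first product (K = 0.101 M, k = 218 /s)
    second substrate + loaded enzyme ⇌ second complex (K = 78.0 /M, k = 2.98 × 10⁵ /M/s)
    second complex → free enzyme + target (k = 924 /s)
    2 loaded enzyme ⇌ resting dimer, settled at all times (K = 2.20 × 10⁶ /M)
    2 free enzyme → spent catalyst (k = 6840 /M/s)

First complex goes on to loaded enzyme, a step that takes no second substrate, at 13000 /min per first complex, slower than second complex gives target at 55400 /min per second complex. At 0.200 min first complex holds 45.3% of the catalyst in the flask, more than the 10.6% in second complex.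

The numbers in the tables are simulated for an exercise, noise included.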